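**Retrosynthetic overview** (atoms numbered by their position in the target SMILES)
1. The strategy rests on the cyclopropane C6/C20/C21: C6 carries the two oxygenated one-carbon arms C5 (O4) and C7 (O8), and C20 and C21 carry the trans branches C19 and C22. This is an oxidised gem-dimethylcyclopropane with the carbon pattern of (1R,3R)-trans-chrysanthemic acid.
2. Key disconnection: C5–O4 and C7–O8 are made together by a twofold carboxyl-directed methyl C–H lactonisation of (1R,2R)-trans-caronic acid 3, giving the C2-symmetric dilactone 5 (two γ-lactone rings, C6 set). One half-reduction then tells the two arms apart.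
3. C22 arm: lactol → vinyl → cross-metathesis/hydrogenation → methyl ketone → asymmetric allylation (C24) → silyl enol ether C18=C13. C19 arm: lactone → N-methoxy-N-methylamide → aldehyde, with O8 parked as a pivalate.
4. Ring order: cyclopropane (chiral pool) → two lactones (step 2) → dihydropyran and seven-membered carbocycle (ring A) together by Knoevenagel/intramolecular oxa-Diels–Alder (C19–C18, O12–C13) → oxepane last by Williamson closure O8–C9.
5. The drawn isomer is strained (ring A trans-fused to the cyclopropane), so C19 and C18 are fixed in the cycloaddition while C10 is still free, and the last ring is closed by an irreversible SN2 step that cannot change a stereocentre. C13 is set in the final acetylation.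

Key step: step 2

Assumption: the target is made exactly as drawn (C19 and C22 trans on the cyclopropane, so ring A is a trans-fused bicyclo[5.1.0]octane), and silyl enol ether 15 is used as an E/Z mixture because C13 is set only in the last step.

Step 1
Reactants: 1 (1R,3R)-trans-chrysanthemic acid
Product: 3 (1R,2R)-trans-caronic acid, via caronaldehydic acid 2 (not isolated)
Conditions: RuCl3·xH2O (2 mol %), NaIO4 (4 equiv), MeCN/EtOAc/H2O, 0 °C → rt
Reagents that add atoms: sodium periodate, [Na+].[O-]I(=O)(=O)=O; water, O
Why: RuO4 generated in situ cleaves the trisubstituted isobutenyl double bond oxidatively (RuCl3/NaIO4 alkene cleavage) to the carboxylic acid, and the two ring stereocentres are not touched.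

Step 2
Reactants: 3 (1R,2R)-trans-caronic acid
Product: 5 C2-symmetric dilactone, via monolactone acid 4 (not isolated)
Conditions: Pd(OAc)2 (15 mol %), N-acetylglycine (30 mol %), NaOAc (1 equiv), t-BuOOH (6 equiv, in decane), (CF3)2CHOH, 70 °C
Reagents that add atoms: none
Why: Proposed new method: carboxylate-bound divalent palladium cleaves a C–H bond of the methyl group cis to it by concerted metalation–deprotonation through a six-membered palladacycle, the peroxide oxidises the alkylpalladium to tetravalent palladium, and C–O reductive elimination with the carboxylate's own oxygen releases the γ-lactone; the same sequence then runs on the second carboxyl/methyl pair of 4. The closest known reaction type is the Pd(OAc)2-catalysed γ-C(sp3)–H lactonisation of free aliphatic carboxylic acids, which has not been shown twice on one molecule or on cyclopropyl methyl groups. Each of the two rings closes as a five-membered lactone in the 5-exo-tet sense (carboxylate oxygen onto the palladium-bound CH2), cis-fused to the cyclopropane. C6 becomes the one new stereocentre and is dictated by C20 and C21, because each carboxyl can reach only the methyl on its own ring face (C19 carboxyl → C7–O8, C22 carboxyl → C5–O4). The step needs methyl over cyclopropyl C–H selectivity and an intact three-membered ring: palladation of a ring C–H could only end in a bicyclobutane-type β-lactone and is therefore unproductive, and no radical or cation is formed at a cyclopropylcarbinyl carbon.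

Step 3
Reactants: 5 C2-symmetric dilactone
Product: 6 monolactol–lactone
Conditions: iBu2AlH (1.0 equiv), CH2Cl2, −78 °C
Reagents that add atoms: none
Why: The two lactones are homotopic (C2 axis through C6), so half-reduction of one lactone to the lactol with one equivalent of iBu2AlH gives a single constitutional isomer and tells the C22/C5 arm from the C19/C7 arm.

Step 4
Reactants: 6 monolactol–lactone
Product: 7 vinyl alcohol lactone
Conditions: Ph3PCH3Br (2.5 equiv), KOtBu (2.4 equiv), THF, 0 °C
Reagents that add atoms: methyltriphenylphosphonium bromide, C[P+](c1ccccc1)(c1ccccc1)c1ccccc1.[Br-]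
Why: Wittig methylenation of the ring-opened hydroxy-aldehyde form of the lactol is far faster than attack of the non-stabilised ylide on the remaining lactone, and the freed C5 alkoxide sits on the opposite ring face and cannot reach that lactone.

Step 5
Reactants: 7 vinyl alcohol lactone
Product: 8 TBS ether
Conditions: TBSCl, imidazole, DMF, rt
Reagents that add atoms: tert-butyldimethylsilyl chloride, CC(C)(C)[Si](C)(C)Cl
Why: Standard silylation of the primary alcohol protects O4 until the final acetylation.

Step 6
Reactants: 8 TBS ether
Product: 9 (E)-enone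
Conditions: methyl vinyl ketone (3 equiv), second-generation Grubbs catalyst (H2IMes)(PCy3)Cl2Ru=CHPh (5 mol %), CH2Cl2, 40 °C
Reagents that add atoms: methyl vinyl ketone, CC(=O)C=C
Why: Olefin cross-metathesis of the monosubstituted vinylcyclopropane with an electron-poor partner is selective for the E-enone and brings in C23, C24, C25 and O26.

Step 7
Reactants: 9 (E)-enone
Product: 10 methyl ketone
Conditions: H2 (1 atm), RhCl(PPh3)3 (5 mol %), benzene, rt
Reagents that add atoms: none
Why: Homogeneous hydrogenation saturates the unhindered disubstituted enone double bond and leaves the cyclopropane, the lactone and the ketone intact.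

Step 8
Reactants: 10 methyl ketone
Product: 11 (S)-tertiary homoallylic alcohol
Conditions: allylB(OiPr)2 (1.5 equiv), 3,3'-Br2-BINOL (15 mol %; the antipode that gives Re-face attack, to be confirmed on a model methyl ketone), PhCH3/PhCF3 3:1, −35 °C
Reagents that add atoms: allyldiisopropoxyborane, C=CCB(OC(C)C)OC(C)C
Why: Chiral-diol-catalysed asymmetric allylboration of a methyl ketone is reagent-controlled, allyl being delivered to the Re face (methyl as the small group), which sets C24 as S; the remote ring stereocentres have no influence.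

Step 9
Reactants: 11 (S)-tertiary homoallylic alcohol
Product: 12 TES ether
Conditions: TESOTf, 2,6-lutidine, CH2Cl2, −78 → 0 °C
Reagents that add atoms: triethylsilyl trifluoromethanesulfonate, CC[Si](CC)(CC)OS(=O)(=O)C(F)(F)F
Why: Silyl triflate/2,6-lutidine silylation caps the hindered tertiary alcohol, and the TES ether blocks retro-aldol and elimination chemistry at C24 in the later aldehyde stages.

Step 10
Reactants: 12 TES ether
Product: 14 C13 aldehyde, via ozonide 13 (not isolated)
Conditions: O3, CH2Cl2, −78 °C; then Me2S, −78 °C → rt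
Reagents that add atoms: ozone, [O-][O+]=O
Why: Ozonolysis with reductive work-up cleaves the only C=C bond and gives the C13 aldehyde with C18 as its α-carbon.

Step 11
Reactants: 14 C13 aldehyde
Product: 15 TIPS enol ether
Conditions: TIPSOTf, Et3N, CH2Cl2, 0 °C → rt
Reagents that add atoms: triisopropylsilyl trifluoromethanesulfonate, CC(C)[Si](C(C)C)(C(C)C)OS(=O)(=O)C(F)(F)F
Why: Soft enolisation (silyl triflate/amine) turns the aldehyde into its silyl enol ether, the electron-rich 2π partner for the cycloaddition, and its E/Z ratio does not matter because C13 is reset later.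

Step 12
Reactants: 15 TIPS enol ether
Product: 17 amide pivalate, via hydroxy amide 16 (not isolated)
Conditions: MeNH(OMe)·HCl (3 equiv), iPrMgCl (6 equiv), THF, −20 → 0 °C; then PivCl, DMAP (cat.), 0 °C → rt
Reagents that add atoms: N,O-dimethylhydroxylamine hydrochloride, CNOC.Cl; pivaloyl chloride, CC(C)(C)C(=O)Cl
Why: Aminolysis of the γ-lactone with the chloromagnesium amide gives the N-methoxy-N-methylamide at C19 and frees O8–H on C7, which is acylated in the same flask before it can re-lactonise; the pivalate later keeps O8 from adding to the heterodiene.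

Step 13
Reactants: 17 amide pivalate
Product: 18 C19 aldehyde
Conditions: iBu2AlH (1.2 equiv), THF, −78 °C
Reagents that add atoms: none
Why: Hydride reduction of an N-methoxy-N-methylamide stops at a chelated hemiaminal that gives the aldehyde on work-up and is much faster than attack on the hindered pivalate; C20 does not epimerise because the aldehyde is already trans to the C22 chain.

Step 14
Reactants: 18 C19 aldehyde
Product: 20 tricyclic dihydropyran aldehyde, via alkylidene malonaldehyde 19 (not isolated)
Conditions: NaOCH=CHCHO (1.5 equiv), AcOH (1.5 equiv), ethylenediammonium diacetate (20 mol %), MeCN/CH2Cl2, 0.005 M, 0 → 40 °C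
Reagents that add atoms: malonaldehyde sodium salt, [Na+].[O-]/C=C/C=O
Why: In this domino Knoevenagel condensation/intramolecular inverse-electron-demand oxa-Diels–Alder reaction, 19 reacts as a 1-oxadiene with the tethered silyl enol ether to form C19–C18 and O12–C13; allylic strain keeps C20–H in the plane of the C19=C10 bond, so the tether from C21 reaches only the face that gives 19R, and ring A can span only the mode with H18 and H19 cis (18R), while C13 is formed as a mixture.

Step 15
Reactants: 20 tricyclic dihydropyran aldehyde
Product: 21 diol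
Conditions: iBu2AlH (5 equiv), CH2Cl2, −78 → −20 °C
Reagents that add atoms: none
Why: Hydride reduction takes the vinylogous formate aldehyde to the allylic alcohol (1,2-reduction) and cleaves the pivalate in one operation, freeing C9–OH and O8–H while all silyl groups stay.

Step 16
Reactants: 21 diol
Product: 23 tetracyclic oxepane, via C9 tosylate 22 (not isolated)
Conditions: NaH (2.5 equiv), THF, 0 °C; then 1-(p-toluenesulfonyl)imidazole (1.05 equiv), 0.005 M, 0 °C → rt
Reagents that add atoms: none
Why: In this one-pot sulfonylation/intramolecular Williamson etherification the less hindered allylic C9 alkoxide is tosylated and the C7 alkoxide (O8) displaces the tosylate (7-exo-tet), an irreversible SN2 step that pays the strain of the last ring without touching a stereocentre; tosylation at the other oxygen would give the same ether.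

Step 17
Reactants: 23 tetracyclic oxepane
Product: 24 triol
Conditions: Bu4NF (6 equiv), AcOH (6 equiv), THF, 0 °C → rt
Reagents that add atoms: none
Why: Buffered fluoride desilylation removes the primary TBS ether, the anomeric TIPS acetal and the tertiary TES ether, and the acetic acid keeps the medium non-basic so that the lactol does not open by retro-aldol cleavage.

Step 18
Reactants: 24 triol
Product: 25 target CNP0250836.2
Conditions: Ac2O, pyridine, CH2Cl2, 0 °C → rt
Reagents that add atoms: acetic anhydride, CC(=O)OC(C)=O
Why: Acetylation with Ac2O/pyridine takes the primary alcohol and the lactol hydroxyl but not the hindered tertiary alcohol, and the mutarotating lactol is expected to be acylated as the anomer with OAc anti to the quaternary C24 substituent on C18, which is 13R.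

**Compound list**
1 | (1R,3R)-trans-chrysanthemic acid | OC(=O)[C@@H]1[C@@H](C=C(C)C)C1(C)C | starting material
2 | (1R,3R)-3-formyl-2,2-dimethylcyclopropane-1-carboxylic acid (caronaldehydic acid; formed and consumed in step 1) | OC(=O)[C@@H]1[C@@H](C=O)C1(C)C | intermediate
3 | (1R,2R)-3,3-dimethylcyclopropane-1,2-dicarboxylic acid (trans-caronic acid) | OC(=O)[C@@H]1[C@@H](C(=O)O)C1(C)C | intermediate
4 | monolactone acid, 5-methyl-2-oxo-3-oxabicyclo[3.1.0]hexane-6-carboxylic acid with the lactone between the C19 carboxyl and C7 and the C22 carboxyl exo (formed and consumed in step 2) | O=C1[C@@H]2[C@@H](C(=O)O)[C@]2(C)CO1 | intermediate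
5 | (5R,6R)-3,8-dioxatricyclo[4.3.0.0(1,5)]nonane-4,7-dione, the C2-symmetric bis-γ-lactone | O=C1OC[C@@]23COC(=O)[C@@H]2[C@@H]13 | intermediate
6 | monolactol of 5: C22 is a hemiacetal carbon (anomer mixture), the C19 lactone is intact | O=C1[C@@H]2[C@@H](C3O)[C@]2(CO3)CO1 | intermediate
7 | 5-(hydroxymethyl)-6-exo-vinyl-3-oxabicyclo[3.1.0]hexan-2-one (C5–OH free, vinyl C22=C23 trans to C19) | O=C1[C@@H]2[C@@H](C=C)[C@]2(CO)CO1 | intermediate
8 | TBS ether of 7 | O=C1[C@@H]2[C@@H](C=C)[C@]2(CO[Si](C)(C)C(C)(C)C)CO1 | intermediate
9 | (E)-enone, the 6-exo-[(E)-3-oxobut-1-enyl] analogue of 8 | O=C1[C@@H]2[C@@H](/C=C/C(C)=O)[C@]2(CO[Si](C)(C)C(C)(C)C)CO1 | intermediate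
10 | methyl ketone, the 6-exo-(3-oxobutyl) analogue of 8 | O=C1[C@@H]2[C@@H](CCC(C)=O)[C@]2(CO[Si](C)(C)C(C)(C)C)CO1 | intermediate
11 | tertiary homoallylic alcohol, the 6-exo-[(3S)-3-hydroxy-3-methylhex-5-enyl] analogue of 8 | O=C1[C@@H]2[C@@H](CC[C@](C)(O)CC=C)[C@]2(CO[Si](C)(C)C(C)(C)C)CO1 | intermediate
12 | TES ether of 11 | O=C1[C@@H]2[C@@H](CC[C@](C)(O[Si](CC)(CC)CC)CC=C)[C@]2(CO[Si](C)(C)C(C)(C)C)CO1 | intermediate
13 | ozonide (1,2,4-trioxolane) of 12 (formed and consumed in step 10) | O=C1[C@@H]2[C@@H](CC[C@](C)(O[Si](CC)(CC)CC)CC3OCOO3)[C@]2(CO[Si](C)(C)C(C)(C)C)CO1 | intermediate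
14 | C13 aldehyde, the 6-exo-[(3S)-3-methyl-5-oxo-3-(triethylsilyloxy)pentyl] analogue of 8 | O=C1[C@@H]2[C@@H](CC[C@](C)(O[Si](CC)(CC)CC)CC=O)[C@]2(CO[Si](C)(C)C(C)(C)C)CO1 | intermediate
15 | TIPS enol ether of 14 (C18=C13–OTIPS, E/Z mixture) | O=C1[C@@H]2[C@@H](CC[C@](C)(O[Si](CC)(CC)CC)C=CO[Si](C(C)C)(C(C)C)C(C)C)[C@]2(CO[Si](C)(C)C(C)(C)C)CO1 | intermediate
16 | ring-opened hydroxy N-methoxy-N-methylamide (amide at C19, free C7–OH; formed and consumed in step 12) | CON(C)C(=O)[C@@H]1[C@@H](CC[C@](C)(O[Si](CC)(CC)CC)C=CO[Si](C(C)C)(C(C)C)C(C)C)[C@]1(CO[Si](C)(C)C(C)(C)C)CO | intermediate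
17 | pivalate of 16 (C7–OPiv) | CON(C)C(=O)[C@@H]1[C@@H](CC[C@](C)(O[Si](CC)(CC)CC)C=CO[Si](C(C)C)(C(C)C)C(C)C)[C@]1(CO[Si](C)(C)C(C)(C)C)COC(=O)C(C)(C)C | intermediate
18 | cyclopropanecarbaldehyde (C19 aldehyde; C7–OPiv, C5–OTBS, C24–OTES, TIPS enol ether) | O=C[C@@H]1[C@@H](CC[C@](C)(O[Si](CC)(CC)CC)C=CO[Si](C(C)C)(C(C)C)C(C)C)[C@]1(CO[Si](C)(C)C(C)(C)C)COC(=O)C(C)(C)C | intermediate
19 | alkylidene malonaldehyde, C19=C10(CHO)2 (formed and consumed in step 14) | O=CC(C=O)=C[C@@H]1[C@@H](CC[C@](C)(O[Si](CC)(CC)CC)C=CO[Si](C(C)C)(C(C)C)C(C)C)[C@]1(CO[Si](C)(C)C(C)(C)C)COC(=O)C(C)(C)C | intermediate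
20 | cycloadduct: 2-(triisopropylsilyloxy)-3,4-dihydro-2H-pyran-5-carbaldehyde cis-fused (H18/H19 syn) to the seven-membered carbocycle, itself trans-fused to the cyclopropane; C13 epimer mixture | O=CC1=COC(O[Si](C(C)C)(C(C)C)C(C)C)[C@@H]2[C@H]1[C@@H]3[C@@H](CC[C@]2(C)O[Si](CC)(CC)CC)[C@]3(CO[Si](C)(C)C(C)(C)C)COC(=O)C(C)(C)C | intermediate
21 | diol (C9–OH and C7–OH free) | OCC1=COC(O[Si](C(C)C)(C(C)C)C(C)C)[C@@H]2[C@H]1[C@@H]3[C@@H](CC[C@]2(C)O[Si](CC)(CC)CC)[C@]3(CO[Si](C)(C)C(C)(C)C)CO | intermediate
22 | C9 tosylate of 21 (formed and consumed in step 16) | Cc1ccc(cc1)S(=O)(=O)OCC1=COC(O[Si](C(C)C)(C(C)C)C(C)C)[C@@H]2[C@H]1[C@@H]3[C@@H](CC[C@]2(C)O[Si](CC)(CC)CC)[C@]3(CO[Si](C)(C)C(C)(C)C)CO | intermediate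
23 | tetracyclic tris-silyl ether (oxepane closed; C5–OTBS, C13–OTIPS, C24–OTES) | CC(C)(C)[Si](C)(C)OC[C@@]12COCC3=COC(O[Si](C(C)C)(C(C)C)C(C)C)[C@@H]4[C@H]3[C@@H]1[C@H]2CC[C@]4(C)O[Si](CC)(CC)CC | intermediate
24 | triol (C5–OH, C13 lactol OH as anomer mixture, C24–OH) | OC[C@@]12COCC3=COC(O)[C@@H]4[C@H]3[C@@H]1[C@H]2CC[C@]4(C)O | intermediate
25 | CNP0250836.2 | CC(=O)OC[C@@]12COCC3=CO[C@H](OC(C)=O)[C@@H]4[C@H]3[C@@H]1[C@H]2CC[C@]4(C)O | target

**Total step count:** 18. **Longest linear sequence:** 18 steps (from 1).

**Steps most likely to fail**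

1. Step 2 (proposed new method). The carboxylate may fail to bring palladium onto the methyl C–H bond, because the palladacycle has to form on a rigid cyclopropane. Palladium may instead insert into a ring C–H or C–C bond, or the second lactonisation may stall at 4.
 Fallback (known reactions only, no C–H oxidation): the two oxygenated arms come in with the building block. It sets out from none of the numbered compounds (1–4 are bypassed; it starts from commercial 2,2-dimethyl-1,3-dioxan-5-one) and comes back to the route at 5. Horner–Wadsworth–Emmons olefination with triethyl phosphonoacetate/NaH gives ethyl 2-(2,2-dimethyl-1,3-dioxan-5-ylidene)acetate F1. Sulfur-ylide cyclopropanation of this enoate with (CH3)2S=CHCO2Et (Michael-initiated ring closure, trans-selective) gives racemic diethyl trans-6,6-dimethyl-5,7-dioxaspiro[2.5]octane-1,2-dicarboxylate F2. Aqueous CF3CO2H removes the acetonide, and each hydroxymethyl group lactonises onto the ester on its own face to give the racemic dilactone F3. F3 is separated into its enantiomers on a chiral stationary phase to give 5.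

2. Step 14. Ring A is strained, so the intramolecular cycloaddition may be slower than oligomerisation of heterodiene 19 or intermolecular cycloaddition. Facial selectivity at C19 may also erode if the reaction has to be forced thermally.
 Fallback: give up the concerted cycloaddition and close ring A by a stepwise, Lewis-acid-driven ionic addition. It sets out from 18 and comes back at 20. 19 is generated as in step 14 at −20 °C and treated in the same flask at −78 °C with Yb(OTf)3. This is an intramolecular Mukaiyama–Michael addition of the silyl enol ether to the chelated alkylidene malonaldehyde, in which only the C18–C19 bond is made, through an open transition state. On aqueous work-up the resulting enol closes onto the C13 aldehyde to give the lactol F4, and TIPSOTf/2,6-lutidine silylates the lactol hydroxyl to give 20.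

3. Step 16. The allylic tosylate next to the enol ether may ionise, so that O8 attacks C11 (allylic transposition to a bridged acetal) instead of C9. The strained ring may also close too slowly and give oligomers.
 Fallback: invert the polarity so that the electrophilic carbon is the non-allylic C7. It sets out from 21 and comes back at 23. Selective acetylation of the less hindered allylic C9 hydroxyl (Ac2O, 2,4,6-collidine, −40 °C) gives the monoacetate F5. MsCl/Et3N converts the C7 hydroxyl into the acetate mesylate F6. K2CO3 in methanol removes the acetate, and the C9 alkoxide displaces the mesylate at C7 (7-exo-tet SN2 at a carbon that cannot undergo allylic transposition), giving 23.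

Further compounds
F1 | step 2 | ethyl 2-(2,2-dimethyl-1,3-dioxan-5-ylidene)acetate | CCOC(=O)C=C1COC(C)(C)OC1
F2 | step 2 | racemic diethyl trans-6,6-dimethyl-5,7-dioxaspiro[2.5]octane-1,2-dicarboxylate (relative configuration shown) | CCOC(=O)[C@@H]1[C@@H](C(=O)OCC)C12COC(C)(C)OC2
F3 | step 2 | racemic 3,8-dioxatricyclo[4.3.0.0(1,5)]nonane-4,7-dione (racemate of 5) | O=C1OCC23COC(=O)C2C13
F4 | step 14 | lactol corresponding to 20 (C13–OH instead of C13–OTIPS) | O=CC1=COC(O)[C@@H]2[C@H]1[C@@H]3[C@@H](CC[C@]2(C)O[Si](CC)(CC)CC)[C@]3(CO[Si](C)(C)C(C)(C)C)COC(=O)C(C)(C)C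
F5 | step 16 | C9 monoacetate of 21 | CC(=O)OCC1=COC(O[Si](C(C)C)(C(C)C)C(C)C)[C@@H]2[C@H]1[C@@H]3[C@@H](CC[C@]2(C)O[Si](CC)(CC)CC)[C@]3(CO[Si](C)(C)C(C)(C)C)CO
F6 | step 16 | C9 acetate C7 mesylate of 21 | CC(=O)OCC1=COC(O[Si](C(C)C)(C(C)C)C(C)C)[C@@H]2[C@H]1[C@@H]3[C@@H](CC[C@]2(C)O[Si](CC)(CC)CC)[C@]3(CO[Si](C)(C)C(C)(C)C)COS(C)(=O)=O
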